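(The earlier runs and the new flask are simulated on assumed constants.)

The complex with one exchanged is a middleman: the starting complex feeds it and something takes it away, and how much stands in your flask depends on how those two rates compare.

| flask | starting complex | incoming ligand | remark | time |
|---|---|---|---|---|
| teal | 0.34 M | 2 equiv | run made earlier |  |
| red | 0.75 M | 2 equiv | run made earlier |  |
| flask | 0.50 M | 2.00 equiv |  | 4.0 d |

| run | time / d | complex with one exchanged / % | complex with two exchanged / % |
|---|---|---|---|
| teal | 0.0833 | 6.4 | 0 |
| teal | 0.167 | 8.8 | 0 |
| teal | 0.250 | 10.5 | 0.4 |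
| teal | 0.500 | 10.2 | 0.4 |
| teal | 1.04 | 6.6 | 1.0 |
| teal | 2.08 | 2.6 | 1.4 |
| teal | 4.00 | 0.9 | 0.2 |
| red | 0.0833 | 11.6 | 0 |
| red | 0.167 | 16.2 | 0.7 |
| red | 0.250 | 18.5 | 0.3 |
| red | 0.500 | 14.4 | 0 |
| red | 1.04 | 6.2 | 0 |
| red | 2.08 | 1.9 | 0 |
| red | 4.00 | 0.1 | 0.5 |

(readings scatter by 0.5 percentage points)

- the moment within 4.0 d at which there is most complex with one exchanged
- the amount of complex with one exchanged, in percent of the starting complex charged, at that time
- the first time at which complex with one exchanged reaches 4.3%, in the same percent



1. **First instants.** The first readings climb with the charge, 6.4% in teal and 11.6% in red at 0.0833 d. Scale both to 0.50 M, average them and draw a straight line, and 4.3% comes at 1.00 h. The rise bends, so I expect a little sooner.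

2. **Middle.** Teal reads 10.5% and red 18.5% at 0.250 d. I take these as their tops and expect yours between 0.250 d and 0.500 d. Treat the chain as two first-order steps, the making one pseudo-first-order with [incoming ligand] held near its charge. With a ratio of making constant to loss constant, the top, as a fraction of the charge, is that ratio raised to the power one over (one minus the ratio). Solved backwards, the tops give 0.146 for teal and 0.312 for red. Per molar of starting complex that is 0.429 M⁻¹ and 0.416 M⁻¹, so on these readings the ratio grows with the charge. With the mean, 0.423 M⁻¹, I reckon the feed ratio, making constant over loss constant, at 0.211 in your flask. That reckons your top at 13.9%.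

3. **End.** From 0.250 d to 2.08 d teal loses 7.9 percentage points of complex with one exchanged but gains 1 point of complex with two exchanged, so most of the loss goes somewhere these readings don't show.

The forecast gave 0.28 d, 14% and 0.75 h, holding that “The rise barely depends on concentration, but the amplitude and fall do”.

The flask gives 0.306 d, 14.2% and 0.877 h.

    starting complex + incoming ligand ⇌ leaving ligand + complex with one exchanged (K = 0.730, k = 0.0560 M⁻¹ h⁻¹)
    complex with one exchanged + incoming ligand ⇌ leaving ligand + complex with two exchanged (K = 0.680, k = 0.00257 M⁻¹ h⁻¹)
    complex with two exchanged + incoming ligand ⇌ leaving ligand + complex with three exchanged (K = 23.0, k = 0.0415 M⁻¹ h⁻¹)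
    complex with one exchanged → decomposed reagent (k = 0.217 h⁻¹)

While the starting complex fell to 69.2% at 0.305 d, the step to decomposed reagent, half-life 0.13 d, took complex with one exchanged faster than the second exchange, forward half-life 11 d at the charged amounts. At the top of your flask, complex with one exchanged over starting complex is 0.205, beside a reckoned feed ratio of 0.211. For a neighbour flask with 0.500 equiv of incoming ligand, the feed ratio reckons to 0.0528 and the top to 4.48%, and that neighbour flask peaks at 4.36%.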